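**Retrosynthetic overview**

1. The target comes from (13S)-labdane-8α,15-diol 17 by selective O-acetylation; 17 comes from the 8α-hydroxy-3-oxolabda-1,6-diene 15 by hydrogenation and Wolff–Kishner removal of a relay carbonyl at C3.
2. Ring A is formed last, from the monocyclic ring-B aldehyde 10 and 2-iodo-3-methylbut-2-ene 12, in one [3+3] domino: Cu-catalysed O-vinylation of the 7β-hydroxyl, Claisen shift (C4–C5), aldol condensation (C1–C2).
3. Enabling feature: in ring B (C5–C10), C5 is the γ-terminus of the allylic alcohol C5=C6–C7(β-OH) and the formyl carbon C1 sits on the neighbouring quaternary C10. The C7 oxygen relays C4 suprafacially onto C5 (5α-H, trans fusion), leaves ring B and becomes the C3 carbonyl that activates C2 for closure onto C1.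
4. Ring B is formed first by an enantioselective Diels–Alder reaction of the citronellol-derived (E)-enal 4 (C13 from the chiral pool) with dienyl acetate 6, which sets C9/C10; Pd-elimination to diene 8 and α-epoxidation/hydrolysis then set C8 and the C7 relay hydroxyl.

Key step: step 8

Remark: the target SMILES encodes (5S,8R,9R,10S,13S)-8-hydroxylabdan-15-yl acetate (8α-OH, normal labdane series); labdane numbering (C1–C20) and α/β face descriptors are used throughout.

**Route**

Step 1
Reactants: 1 (S)-citronellol
Product: 2 (3S)-3,7-dimethyloct-6-en-1-yl pivalate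
Conditions: PivCl, pyridine, DMAP (cat.), CH2Cl2, 0 °C → rt
Reagents that add atoms: pivaloyl chloride CC(C)(C)C(Cl)=O
Why: DMAP-catalysed acylation of the primary alcohol; the pivalate has no enolisable hydrogens, should survive metathesis, Lewis acid, Pd(0), dilute acid, carbonate base and hydrogenation, and is removed without an extra step in step 10.

Step 2
Reactants: 2 (3S)-3,7-dimethyloct-6-en-1-yl pivalate; 3 methacrolein
Product: 4 (3S,6E)-3,7-dimethyl-8-oxooct-6-en-1-yl pivalate
Conditions: methacrolein (5 equiv), second-generation Ru–NHC isopropoxybenzylidene metathesis catalyst (5 mol %), CH2Cl2, 40 °C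
Reagents that add atoms: none
Why: Olefin cross-metathesis of the prenyl-type trisubstituted alkene with excess methacrolein expels volatile isobutene and should give the thermodynamically preferred (E)-2-methyl-2-enal, leaving the remote C13 stereocentre untouched.

Step 3
Reactants: 5 (E)-pent-2-enal
Product: 6 (1E,3E)-penta-1,3-dien-1-yl acetate
Conditions: isopropenyl acetate, TsOH (cat.), Cu(OAc)2 (cat.), 95 °C, acetone distilled off
Reagents that add atoms: isopropenyl acetate CC(=C)OC(C)=O
Why: Acid-catalysed acetyl transfer to the dienol of the enal (enol acetate formation through γ-deprotonation) gives the dienyl acetate, driven by removal of acetone.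

Step 4
Reactants: 4 (3S,6E)-3,7-dimethyl-8-oxooct-6-en-1-yl pivalate; 6 (1E,3E)-penta-1,3-dien-1-yl acetate
Product: 7 (3S)-5-[5-acetoxy-6-formyl-2,6-dimethylcyclohex-3-en-1-yl]-3-methylpentyl pivalate (side chain on C9 β, ring methyl C20 β, formyl α; drawn as the formyl-endo isomer with 5-acetoxy α and 2-methyl α)
Conditions: (R)-o-tolyl-oxazaborolidinium triflimide (prolinol-derived chiral boron Lewis acid, 20 mol %), CH2Cl2, −78 → −40 °C
Reagents that add atoms: none
Why: Catalytic enantioselective Diels–Alder reaction in which the acetoxy group directs the "ortho" orientation (acetoxy-bearing terminus to the formyl-bearing carbon), suprafacial addition to the (E)-enal puts the C20 methyl and the side chain cis, and the chiral boron cation shields one enal face so that the diene adds to the 2-Si,3-Re face and fixes C9 and C10 (the (R)-catalyst is expected from the usual formyl C–H···O binding model, otherwise its mirror image is used); the configuration at the acetoxy- and methyl-bearing carbons is irrelevant because both become sp2 in step 5.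

Step 5
Reactants: 7 Diels–Alder adduct
Product: 8 (3S)-5-[6-formyl-2,6-dimethylcyclohexa-2,4-dien-1-yl]-3-methylpentyl pivalate (side chain and 6-methyl cis, both β; formyl α)
Conditions: Pd(PPh3)4 (5 mol %), Et3N, THF, 65 °C
Reagents that add atoms: none
Why: Pd(0) ionises the allylic acetate to a π-allyl complex whose only β-hydrogen sits on the methyl-bearing carbon and is syn to palladium in either adduct epimer, so β-hydride elimination (Tsuji–Trost-type elimination) should funnel both epimers into the same conjugated diene without touching C9 or the quaternary C10.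

Step 6
Reactants: 8 cyclohexadiene aldehyde
Product: 10 (3S)-5-[6-formyl-2,3-dihydroxy-2,6-dimethylcyclohex-4-en-1-yl]-3-methylpentyl pivalate (C8: α-OH, β-CH3; C7: β-OH; trans-diol), via vinyl epoxide 9 (not isolated)
Conditions: dimethyldioxirane, acetone, −40 → −20 °C; then HClO4 (cat.), THF/H2O, 0 °C
Reagents that add atoms: dimethyldioxirane CC1(C)OO1; water O
Why: Electrophilic epoxidation should occur at the more substituted C7=C8 bond from the α-face, anti to the β side chain on C9 and the β-methyl on C10 (sets 8α-O), and acid-catalysed hydrolysis then opens the vinyl epoxide by backside attack of water at the allylic C7 (inversion, sets 7β-OH); the non-enolisable aldehyde is expected to be inert to the dioxirane at low temperature.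

Step 7
Reactants: 11 2-bromo-3-methylbut-2-ene
Product: 12 2-iodo-3-methylbut-2-ene
Conditions: NaI, CuI (5 mol %), N,N′-dimethylethane-1,2-diamine (10 mol %), 1,4-dioxane, 110 °C
Reagents that add atoms: sodium iodide [Na+].[I-]
Why: Copper-catalysed halogen exchange (vinylic Finkelstein reaction) converts the commercial vinyl bromide into the vinyl iodide needed for C–O coupling.

Step 8
Reactants: 10 diol aldehyde; 12 2-iodo-3-methylbut-2-ene
Product: 15 (13S)-8α-hydroxy-3-oxolabda-1,6-dien-15-yl pivalate, via allyl vinyl ether 13 (not isolated), via Claisen keto aldehyde 14 (not isolated)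
Conditions: CuI (10 mol %), 3,4,7,8-tetramethyl-1,10-phenanthroline (20 mol %), Cs2CO3 (3 equiv), o-xylene, 120 → 140 °C
Reagents that add atoms: none
Why: An Ullmann-type copper(I)-catalysed C–O coupling (closest precedent: the copper-catalysed domino vinylation/Claisen reaction of allylic alcohols with vinyl iodides) etherifies the secondary allylic 7β-hydroxyl of 10, not the hindered tertiary 8α-hydroxyl, to give 13, whose fully substituted enol-ether carbon is the future C4. At the reaction temperature 13 undergoes a chair-like [3,3]-sigmatropic (Claisen) shift in which the C7–O bond breaks, C4 bonds to C5, the double bond moves to C6=C7 and the relay oxygen becomes the C3 carbonyl of methyl ketone 14. Caesium carbonate then enolises the methyl group (C2) and ring A closes by intramolecular aldol condensation onto the C1 formyl group, a 6-(enolexo)-exo-trig closure followed by E1cB loss of water to the 1-en-3-one; ring A is the only ring closed. The single new stereocentre C5 is fixed by suprafacial 1,3-chirality transfer across the allyl unit: the β-oriented C7 oxygen delivers C4 to the β-face of C5, so H-5 is α and the ring fusion is trans to the C10 methyl, while C4 carries two methyl groups and is not stereogenic. The step needs site selectivity between the two hydroxyls (secured by steric hindrance at the tertiary one), a regiodefined enol ether (secured by the vinyl iodide, so that C4 and not C2 is transferred to C5) and closure only between C2 and C1 (the methyl ketone is the only enolisable carbonyl, and the formyl group is the only electrophile within reach of a six-membered ring).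

Step 9
Reactants: 15 dienone
Product: 16 (13S)-8α-hydroxy-3-oxolabdan-15-yl pivalate
Conditions: H2 (1 atm), Pd/C, EtOAc, Et3N (trace), rt
Reagents that add atoms: none
Why: Heterogeneous hydrogenation should saturate the conjugated C1=C2 bond and the disubstituted C6=C7 bond without creating stereocentres (C1, C2, C6 and C7 all become CH2), with the ketone, tertiary alcohol and pivalate inert under these conditions.

Step 10
Reactants: 16 hydroxy ketone
Product: 17 (13S)-labdane-8α,15-diol
Conditions: N2H4·H2O, KOH, diethylene glycol, 130 °C then 200 °C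
Reagents that add atoms: none
Why: Wolff–Kishner reduction (Huang–Minlon modification) removes the relay carbonyl at C3 through the hydrazone anion and loss of N2, a standard operation on hindered 4,4-dimethyl-3-oxo terpenoids; the hot KOH also saponifies the pivalate, and no stereocentre is α to the carbonyl.

Step 11
Reactants: 17 diol
Product: 18 (13S)-8α-hydroxylabdan-15-yl acetate (target)
Conditions: Ac2O (1.2 equiv), pyridine, CH2Cl2, 0 °C → rt
Reagents that add atoms: acetic anhydride CC(=O)OC(C)=O
Why: Mild acylation should be selective for the primary C15 hydroxyl because the hindered tertiary 8α-hydroxyl is not esterified under these conditions.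

**Compound list**

1 | (S)-citronellol, (3S)-3,7-dimethyloct-6-en-1-ol | OCC[C@@H](C)CCC=C(C)C | starting material
2 | (3S)-3,7-dimethyloct-6-en-1-yl pivalate | CC(C)(C)C(=O)OCC[C@@H](C)CCC=C(C)C | intermediate
3 | methacrolein (2-methylprop-2-enal) | CC(=C)C=O | starting material
4 | (3S,6E)-3,7-dimethyl-8-oxooct-6-en-1-yl pivalate | CC(C)(C)C(=O)OCC[C@@H](C)CC/C=C(\C)C=O | intermediate
5 | (E)-pent-2-enal | CC/C=C/C=O | starting material
6 | (1E,3E)-penta-1,3-dien-1-yl acetate | CC(=O)O/C=C/C=C/C | intermediate
7 | (3S)-5-[5-acetoxy-6-formyl-2,6-dimethylcyclohex-3-en-1-yl]-3-methylpentyl pivalate (side chain β, 6-methyl β, formyl α; formyl-endo isomer drawn) | CC(C)(C)C(=O)OCC[C@@H](C)CC[C@H]1[C@H](C)C=C[C@H](OC(C)=O)[C@]1(C)C=O | intermediate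
8 | (3S)-5-[6-formyl-2,6-dimethylcyclohexa-2,4-dien-1-yl]-3-methylpentyl pivalate (side chain and 6-methyl β, formyl α) | CC(C)(C)C(=O)OCC[C@@H](C)CC[C@H]1C(C)=CC=C[C@]1(C)C=O | intermediate
9 | 7α,8α-epoxide of 8 (vinyl epoxide, oxygen anti to the side chain) | CC(C)(C)C(=O)OCC[C@@H](C)CC[C@H]1[C@]2(C)O[C@@H]2C=C[C@]1(C)C=O | intermediate
10 | (3S)-5-[6-formyl-2,3-dihydroxy-2,6-dimethylcyclohex-4-en-1-yl]-3-methylpentyl pivalate (C8 α-OH/β-CH3, C7 β-OH) | CC(C)(C)C(=O)OCC[C@@H](C)CC[C@H]1[C@](C)(O)[C@@H](O)C=C[C@]1(C)C=O | intermediate
11 | 2-bromo-3-methylbut-2-ene | CC(Br)=C(C)C | starting material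
12 | 2-iodo-3-methylbut-2-ene | CC(I)=C(C)C | intermediate
13 | 7β-O-(3-methylbut-2-en-2-yl) ether of 10 (allyl vinyl ether) | CC(C)(C)C(=O)OCC[C@@H](C)CC[C@H]1[C@](C)(O)[C@@H](OC(C)=C(C)C)C=C[C@]1(C)C=O | intermediate
14 | (3S)-5-[6-formyl-2-hydroxy-2,6-dimethyl-5-(2-methyl-3-oxobutan-2-yl)cyclohex-3-en-1-yl]-3-methylpentyl pivalate (new substituent β on C5) | CC(C)(C)C(=O)OCC[C@@H](C)CC[C@H]1[C@](C)(O)C=C[C@@H](C(C)(C)C(C)=O)[C@]1(C)C=O | intermediate
15 | (13S)-8α-hydroxy-3-oxolabda-1,6-dien-15-yl pivalate | CC(C)(C)C(=O)OCC[C@@H](C)CC[C@@H]1[C@@]2(C)C=CC(=O)C(C)(C)[C@@H]2C=C[C@@]1(C)O | intermediate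
16 | (13S)-8α-hydroxy-3-oxolabdan-15-yl pivalate | CC(C)(C)C(=O)OCC[C@@H](C)CC[C@@H]1[C@@]2(C)CCC(=O)C(C)(C)[C@@H]2CC[C@@]1(C)O | intermediate
17 | (13S)-labdane-8α,15-diol | OCC[C@@H](C)CC[C@@H]1[C@@]2(C)CCCC(C)(C)[C@@H]2CC[C@@]1(C)O | intermediate
18 | (5S,8R,9R,10S,13S)-8-hydroxylabdan-15-yl acetate | CC(=O)OCC[C@@H](C)CC[C@@H]1[C@@]2(C)CCCC(C)(C)[C@@H]2CC[C@@]1(C)O | target

**Step count and risks**

Total step count: 11. Longest linear sequence: 9 (steps 1, 2, 4, 5, 6, 8, 9, 10, 11); steps 3 and 7 are side branches.

Steps most likely to fail:

1. Step 8. The copper-mediated C–O coupling between the hindered secondary allylic alkoxide and the tetrasubstituted vinyl iodide may stall, the crowded Claisen shift may be slower than base-induced erosion of the formyl group at 120–140 °C, or the carbonate may fail to drive the aldol closure. The fallback sets out from 10 and separates the events. Oxidative (Chan–Lam-type) O-vinylation of the 7β-hydroxyl with commercial 4,4,5,5-tetramethyl-2-(3-methylbut-2-en-2-yl)-1,3,2-dioxaborolane (Cu(OAc)2, Et3N, air, CH2Cl2, rt) should give allyl vinyl ether 13, which is isolated. It is rearranged without base (toluene, 140 °C, sealed tube) to keto aldehyde 14, and this is closed in a separate mild aldol condensation (pyrrolidinium acetate, or KOH in MeOH, rt). The fallback comes back to the route at 15 and makes no compound outside the list.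

2. Step 4. The α,β-disubstituted enal may react too slowly with the moderately activated acetoxydiene at the low temperature that catalyst control needs, so facial discrimination (C9/C10 against the fixed C13) may be poor. The fallback sets out from 5 and 4 and moves the stereocontrol to an auxiliary on the diene. The potassium dienolate of 5 (KOt-Bu, THF, −78 °C) is O-acylated with (R)-O-methylmandeloyl chloride to give (1E,3E)-penta-1,3-dien-1-yl (2R)-2-methoxy-2-phenylacetate F1. BF3·OEt2-promoted Diels–Alder reaction of F1 with 4 should give the mandelate adduct F2 under diene-face control (written with the (R)-auxiliary; its enantiomer is used if the opposite sense is found). Pd(0)-elimination of the mandelate as in step 5 comes back to the route at 8.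

3. Step 6. Acid may ionise the vinyl epoxide (SN1-type opening), which would scramble the C7 configuration or give 1,4-diol, and the oxidant may over-oxidise the diene or attack the aldehyde. The fallback sets out from 8 and avoids the epoxide. OsO4 (cat.)/NMO cis-dihydroxylation of the trisubstituted ring double bond from the α-face should give the 7α,8α-cis-diol F3. Mitsunobu inversion of the secondary allylic hydroxyl (4-nitrobenzoic acid, PPh3, DIAD) should give the 7β-(4-nitrobenzoate) F4, and methanolysis (K2CO3, MeOH) comes back to the route at 10.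

Further compounds
F0 | step 8 | none | none
F1 | step 4 | (1E,3E)-penta-1,3-dien-1-yl (2R)-2-methoxy-2-phenylacetate | CO[C@H](c1ccccc1)C(=O)O/C=C/C=C/C
F2 | step 4 | (3S)-5-[6-formyl-5-{[(2R)-2-methoxy-2-phenylacetyl]oxy}-2,6-dimethylcyclohex-3-en-1-yl]-3-methylpentyl pivalate (ring configuration as in 7) | CC(C)(C)C(=O)OCC[C@@H](C)CC[C@H]1[C@H](C)C=C[C@H](OC(=O)[C@H](OC)c2ccccc2)[C@]1(C)C=O
F3 | step 6 | (3S)-5-[6-formyl-2,3-dihydroxy-2,6-dimethylcyclohex-4-en-1-yl]-3-methylpentyl pivalate, 7α,8α-cis-diol | CC(C)(C)C(=O)OCC[C@@H](C)CC[C@H]1[C@](C)(O)[C@H](O)C=C[C@]1(C)C=O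
F4 | step 6 | 7β-(4-nitrobenzoate) of 10 | CC(C)(C)C(=O)OCC[C@@H](C)CC[C@H]1[C@](C)(O)[C@@H](OC(=O)c2ccc(cc2)[N+](=O)[O-])C=C[C@]1(C)C=O
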